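**Retrosynthetic overview**
- The C8 ketone is unmasked last by oxidation of a carbinol; the two esters come from Mitsunobu inversions of the axial 3β- and 9α-alcohols obtained by hydride reduction of an 8-silyloxy-3,9-dione.
- That dione comes from an acyclic α-keto aldehyde in one flask: a carbonyl-ene reaction closes ring B (C7–C8) and creates the isopropenyl group, then a Diels–Alder reaction of the resulting β-methyl enone with a 2-silyloxypentadiene closes ring A (C4–C5 and C1–C10).
- The α-keto aldehyde comes from a Z-selective methylcuprate addition to an ynone built from prenyl bromide, ethynylmagnesium bromide and a silyloxyacetate.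
- Ring order: ring B first, ring A second, without isolation; C4 is then set by equilibration, C3 and C9 by reduction and inversion.

Assumption: the (S,S)-Ph-box ligand is taken to give the (5R,6R) ene product 11 by analogy with α-keto ester ene cyclisations; if the observed sense is opposite, the (R,R)-ligand is used and nothing else changes.
Naming: bicyclic compounds use eremophilane numbering (C14 on C5, C15 on C4, isopropenyl on C7); all are 5β-methyl, 7β-isopropenyl, 10β-H cis-decalins, β being the face of the C5 methyl, and the SMILES are definitive.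

**Route**

Step 1
Reactants: 1 1-bromo-3-methylbut-2-ene (prenyl bromide); 2 ethynylmagnesium bromide
Product: 3 5-methylhex-4-en-1-yne
Conditions: CuCl (5 mol%), THF, 0 °C to rt
Reagents that add atoms: none
Why: Copper-catalysed SN2 coupling of an alkynyl Grignard reagent with a primary allylic bromide occurs at the unhindered α-carbon and creates no stereocentre.

Step 2
Reactants: 3 5-methylhex-4-en-1-yne; 4 ethyl 2-[(tert-butyldimethylsilyl)oxy]acetate
Product: 5 1-[(tert-butyldimethylsilyl)oxy]-7-methyloct-6-en-3-yn-2-one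
Conditions: n-BuLi, THF, −78 °C; then 4, −78 °C; aq NH4Cl
Reagents that add atoms: none
Why: Acylation of the lithium acetylide by the α-silyloxy ester stops at the ynone because the chelated tetrahedral lithium hemiketal survives at −78 °C until work-up.

Step 3
Reactants: 5 1-[(tert-butyldimethylsilyl)oxy]-7-methyloct-6-en-3-yn-2-one
Product: 6 (3Z)-1-[(tert-butyldimethylsilyl)oxy]-4,7-dimethylocta-3,6-dien-2-one
Conditions: Me2CuLi, THF, −78 °C; aq NH4Cl at −78 °C
Reagents that add atoms: lithium dimethylcuprate, [Li+].C[Cu-]C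
Why: Conjugate addition of the cuprate to the ynone is a syn-carbocupration and cold protonation keeps the methyl cis to H, so the acyl group ends cis to the CH2 branch as the later ring closure needs.

Step 4
Reactants: 6 (3Z)-1-[(tert-butyldimethylsilyl)oxy]-4,7-dimethylocta-3,6-dien-2-one
Product: 7 (3Z)-1-hydroxy-4,7-dimethylocta-3,6-dien-2-one
Conditions: HF·pyridine, THF, 0 °C
Reagents that add atoms: none
Why: Buffered fluoride desilylation frees the primary carbinol without touching the Z-enone or the skipped diene.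

Step 5
Reactants: 7 (3Z)-1-hydroxy-4,7-dimethylocta-3,6-dien-2-one
Product: 8 (3Z)-4,7-dimethyl-2-oxoocta-3,6-dienal
Conditions: DMP, pyridine, CH2Cl2, 0 °C; crude 8 used at once
Reagents that add atoms: none
Why: Dess–Martin oxidation of the α-ketol gives the α-keto aldehyde under near-neutral conditions that avoid enolisation and premature cyclisation.

Step 6
Reactants: 9 pent-1-en-3-one (ethyl vinyl ketone)
Product: 10 tert-butyl(dimethyl)[(3Z)-penta-1,3-dien-3-yloxy]silane
Conditions: TBSOTf, Et3N, CH2Cl2, 0 °C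
Reagents that add atoms: tert-butyldimethylsilyl trifluoromethanesulfonate, CC(C)(C)[Si](C)(C)OS(=O)(=O)C(F)(F)F
Why: Soft enolisation of the enone can only occur on the ethyl side and gives the Z-configured 2-silyloxydiene (silyl dienol ether formation).

Step 7
Reactants: 8 (3Z)-4,7-dimethyl-2-oxoocta-3,6-dienal; 10 tert-butyl(dimethyl)[(3Z)-penta-1,3-dien-3-yloxy]silane
Product: 13 8α-hydroxy-4-epi-10βH-eremophil-11-ene-3,9-dione, via hydroxy enone 11 (not isolated), via silyl enol ether cycloadduct 12 (not isolated)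
Conditions: Cu(OTf)2 (10 mol%), (S,S)-Ph-box (11 mol%), 4 Å MS, CH2Cl2, −20 °C to rt; then AlMe3 (1.1 equiv), −40 °C; then 10 (3 equiv), AlBr3 (2 equiv), PhMe, −20 °C; then 1 M HCl, THF, rt
Reagents that add atoms: none
Why: Proposed new method: the aldehyde of the chelated 1,2-dicarbonyl in 8 is a strongly activated enophile, so a Cu(OTf)2–bis(oxazoline) Lewis acid should induce an intramolecular carbonyl-ene reaction with the prenyl group through a chair-like six-membered transition state (closest precedent: Cu–box-catalysed ene cyclisations of olefinic α-keto esters), the ligand fixing C7 and C8 with isopropenyl and hydroxyl trans-diequatorial, after which the chelating α'-aluminoxy enone undergoes an AlBr3/AlMe3-promoted Diels–Alder reaction with diene 10 (closest precedent: mixed aluminium Lewis acid cycloadditions of hindered β-methyl cyclohexenones and anti-selective additions to carvone-type enones), the methyl-bearing diene terminus bonding to the β-carbon C5 and the diene adding suprafacially from the face opposite the C7 isopropenyl group, so that the 5-methyl and 10-H end cis to it in a cis-decalin while the endo-derived 4α-methyl is corrected in step 8.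

Step 8
Reactants: 13 8α-hydroxy-4-epi-10βH-eremophil-11-ene-3,9-dione
Product: 15 8α-[(tert-butyldimethylsilyl)oxy]-10βH-eremophil-11-ene-3,9-dione, via 4-epi silyl ether 14 (not isolated)
Conditions: TBSOTf, 2,6-lutidine, CH2Cl2, −78 °C; then MeOH, DBU, rt
Reagents that add atoms: tert-butyldimethylsilyl trifluoromethanesulfonate, CC(C)(C)[Si](C)(C)OS(=O)(=O)C(F)(F)F
Why: Silyl triflate with a hindered pyridine base silylates the carbinol faster than it enolises the ketones, and DBU then equilibrates C4 through the C3 enolate to the equatorial 4β-methyl, because the axial 4α-methyl is 1,3-diaxial to C9 (silylation then thermodynamic epimerisation).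

Step 9
Reactants: 15 8α-[(tert-butyldimethylsilyl)oxy]-10βH-eremophil-11-ene-3,9-dione
Product: 16 8α-[(tert-butyldimethylsilyl)oxy]-10βH-eremophil-11-ene-3β,9α-diol
Conditions: LiBH(s-Bu)3, THF, −78 to −20 °C; then pH 7 buffer, H2O2
Reagents that add atoms: none
Why: The bulky borohydride attacks both ketones from the equatorial direction, axial approach being blocked at C3 by the axial 5-methyl and at C9 by the axial C4 of ring A, so both new carbinols are axial (sterically controlled ketone reduction).

Step 10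
Reactants: 16 8α-[(tert-butyldimethylsilyl)oxy]-10βH-eremophil-11-ene-3β,9α-diol; 17 angelic acid [(2Z)-2-methylbut-2-enoic acid]
Product: 18 3α-angeloyloxy-8α-[(tert-butyldimethylsilyl)oxy]-10βH-eremophil-11-en-9α-ol
Conditions: PPh3, DIAD, PhMe, 0 °C to rt
Reagents that add atoms: none
Why: The Mitsunobu reaction esterifies with inversion, and the axial C3 carbinol next to a CH2 reacts far faster than the C9 carbinol flanked by two substituted carbons, giving the equatorial 3α-angelate without a base that could isomerise the Z-enoate.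

Step 11
Reactants: 18 3α-angeloyloxy-8α-[(tert-butyldimethylsilyl)oxy]-10βH-eremophil-11-en-9α-ol; 19 senecioic acid (3-methylbut-2-enoic acid)
Product: 20 3α-angeloyloxy-8α-[(tert-butyldimethylsilyl)oxy]-9β-senecioyloxy-10βH-eremophil-11-ene
Conditions: PPh3, DIAD, PhMe, 50 °C
Reagents that add atoms: none
Why: A second, more forcing Mitsunobu inversion turns the remaining axial 9α-carbinol into the equatorial 9β-senecioate, the carboxylate entering from the open convex β-face.

Step 12
Reactants: 20 3α-angeloyloxy-8α-[(tert-butyldimethylsilyl)oxy]-9β-senecioyloxy-10βH-eremophil-11-ene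
Product: 21 3α-angeloyloxy-9β-senecioyloxy-10βH-eremophil-11-en-8α-ol
Conditions: HF·pyridine, pyridine/THF, 0 °C to rt
Reagents that add atoms: none
Why: Acidic fluoride removes the secondary silyl ether without ester cleavage or acyl migration (desilylation).

Step 13
Reactants: 21 3α-angeloyloxy-9β-senecioyloxy-10βH-eremophil-11-en-8α-ol
Product: 22 3α-angeloyloxy-9β-senecioyloxy-10βH-eremophil-11-en-8-one
Conditions: DMP, pyridine, CH2Cl2, 0 °C to rt
Reagents that add atoms: none
Why: Dess–Martin oxidation forms the C8 ketone under non-basic conditions, so the now enolisable C7 and C9 centres keep their configurations and the isopropenyl group does not move into conjugation.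

**Compound list**

1 | 1-bromo-3-methylbut-2-ene (prenyl bromide) | CC(C)=CCBr | starting material
2 | ethynylmagnesium bromide | C#C[Mg]Br | starting material
3 | 5-methylhex-4-en-1-yne | CC(C)=CCC#C | intermediate
4 | ethyl 2-[(tert-butyldimethylsilyl)oxy]acetate | CCOC(=O)CO[Si](C)(C)C(C)(C)C | starting material
5 | 1-[(tert-butyldimethylsilyl)oxy]-7-methyloct-6-en-3-yn-2-one | CC(C)=CCC#CC(=O)CO[Si](C)(C)C(C)(C)C | intermediate
6 | (3Z)-1-[(tert-butyldimethylsilyl)oxy]-4,7-dimethylocta-3,6-dien-2-one | CC(C)=CC/C(C)=C\C(=O)CO[Si](C)(C)C(C)(C)C | intermediate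
7 | (3Z)-1-hydroxy-4,7-dimethylocta-3,6-dien-2-one | CC(C)=CC/C(C)=C\C(=O)CO | intermediate
8 | (3Z)-4,7-dimethyl-2-oxoocta-3,6-dienal | CC(C)=CC/C(C)=C\C(=O)C=O | intermediate
9 | pent-1-en-3-one (ethyl vinyl ketone) | CCC(=O)C=C | starting material
10 | tert-butyl(dimethyl)[(3Z)-penta-1,3-dien-3-yloxy]silane | C/C=C(\O[Si](C)(C)C(C)(C)C)C=C | intermediate
11 | (5R,6R)-6-hydroxy-3-methyl-5-(prop-1-en-2-yl)cyclohex-2-en-1-one | C=C(C)[C@H]1CC(C)=CC(=O)[C@@H]1O | intermediate (not isolated)
12 | 3-[(tert-butyldimethylsilyl)oxy]-8α-hydroxy-4-epi-10βH-eremophila-2,11-dien-9-one | C=C(C)[C@H]1C[C@@]2(C)[C@H](CC=C(O[Si](C)(C)C(C)(C)C)[C@H]2C)C(=O)[C@@H]1O | intermediate (not isolated)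
13 | 8α-hydroxy-4-epi-10βH-eremophil-11-ene-3,9-dione | C=C(C)[C@H]1C[C@@]2(C)[C@H](CCC(=O)[C@H]2C)C(=O)[C@@H]1O | intermediate
14 | 8α-[(tert-butyldimethylsilyl)oxy]-4-epi-10βH-eremophil-11-ene-3,9-dione | C=C(C)[C@H]1C[C@@]2(C)[C@H](CCC(=O)[C@H]2C)C(=O)[C@@H]1O[Si](C)(C)C(C)(C)C | intermediate (not isolated)
15 | 8α-[(tert-butyldimethylsilyl)oxy]-10βH-eremophil-11-ene-3,9-dione | C=C(C)[C@H]1C[C@@]2(C)[C@H](CCC(=O)[C@@H]2C)C(=O)[C@@H]1O[Si](C)(C)C(C)(C)C | intermediate
16 | 8α-[(tert-butyldimethylsilyl)oxy]-10βH-eremophil-11-ene-3β,9α-diol | C=C(C)[C@H]1C[C@@]2(C)[C@H](CC[C@H](O)[C@@H]2C)[C@H](O)[C@@H]1O[Si](C)(C)C(C)(C)C | intermediate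
17 | angelic acid [(2Z)-2-methylbut-2-enoic acid] | OC(=O)/C(C)=C\C | starting material
18 | 3α-angeloyloxy-8α-[(tert-butyldimethylsilyl)oxy]-10βH-eremophil-11-en-9α-ol | C=C(C)[C@H]1C[C@@]2(C)[C@H](CC[C@@H](OC(=O)/C(C)=C\C)[C@@H]2C)[C@H](O)[C@@H]1O[Si](C)(C)C(C)(C)C | intermediate
19 | senecioic acid (3-methylbut-2-enoic acid) | CC(C)=CC(=O)O | starting material
20 | 3α-angeloyloxy-8α-[(tert-butyldimethylsilyl)oxy]-9β-senecioyloxy-10βH-eremophil-11-ene | C=C(C)[C@H]1C[C@@]2(C)[C@H](CC[C@@H](OC(=O)/C(C)=C\C)[C@@H]2C)[C@@H](OC(=O)C=C(C)C)[C@@H]1O[Si](C)(C)C(C)(C)C | intermediate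
21 | 3α-angeloyloxy-9β-senecioyloxy-10βH-eremophil-11-en-8α-ol | C=C(C)[C@H]1C[C@@]2(C)[C@H](CC[C@@H](OC(=O)/C(C)=C\C)[C@@H]2C)[C@@H](OC(=O)C=C(C)C)[C@@H]1O | intermediate
22 | 3α-angeloyloxy-9β-senecioyloxy-10βH-eremophil-11-en-8-one (3R,4R,5R,7R,9R,10S) | C=C(C)[C@H]1C[C@@]2(C)[C@H](CC[C@@H](OC(=O)/C(C)=C\C)[C@@H]2C)[C@@H](OC(=O)C=C(C)C)C1=O | target

**Step count and weak points**

Total: 13 steps. Longest linear sequence: 12 steps (steps 1–5 and 7–13); step 6 is a one-step side branch.

The three steps most likely to fail, each with a fallback: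

Step 7 is the weakest point. The ene cyclisation of an α-keto aldehyde and the cycloaddition on a β-methyl enone carrying a free aluminium alkoxide and an acid-sensitive isopropenyl group are both unproven in this setting. The fallback sets out from 8 and returns at 14. Compound 8 is cyclised with the copper catalyst alone and silylated in the same flask (TBSOTf, 2,6-lutidine) to give (5R,6R)-6-[(tert-butyldimethylsilyl)oxy]-3-methyl-5-(prop-1-en-2-yl)cyclohex-2-en-1-one F1. Ring A is then built ionically in two separate bond-forming events instead of one cycloaddition. A Tf2NH-catalysed Mukaiyama–Michael addition of 10 to C5 of F1, anti to the isopropenyl group, gives 8α,9-bis[(tert-butyldimethylsilyl)oxy]-4-epi-1,10-secoeremophila-1,9,11-trien-3-one F2. A second silyl-transfer Michael closure of the ring enol silane of F2 onto its vinyl ketone gives 3,8α-bis[(tert-butyldimethylsilyl)oxy]-4-epi-10βH-eremophila-2,11-dien-9-one F3. Dilute HCl hydrolyses the enol ether of F3 to 14, and DBU converts 14 into 15 as in step 8.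

Step 10 may give elimination at the strained axial C3 carbinol, partial reaction at C9, or angelate-to-tiglate isomerisation. The fallback sets out from 16 and returns at 18. Mitsunobu inversion with the more acidic 4-nitrobenzoic acid gives 8α-[(tert-butyldimethylsilyl)oxy]-9α-hydroxy-10βH-eremophil-11-en-3α-yl 4-nitrobenzoate F4. K2CO3 in MeOH at 0 °C then gives 8α-[(tert-butyldimethylsilyl)oxy]-10βH-eremophil-11-ene-3α,9α-diol F5. The unhindered equatorial 3α-carbinol of F5 is acylated with retention by the preformed mixed anhydride of 17 and 2,4,6-trichlorobenzoyl chloride (Et3N, PhMe, 80 °C, no DMAP) to give 18; the hindered axial 9α-carbinol stays free.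

Step 11 asks for a Mitsunobu inversion at a carbinol flanked by the ring-fusion carbon and the silyloxy-bearing C8, where elimination towards C10 can compete. The fallback sets out from 18 and returns at 20. The carbinol is converted with Tf2O and pyridine into 3α-angeloyloxy-8α-[(tert-butyldimethylsilyl)oxy]-10βH-eremophil-11-en-9α-yl trifluoromethanesulfonate F6. The axial triflate is then displaced with inversion by CsO2CCH=CMe2 (from 19 and Cs2CO3) with 18-crown-6 in PhMe to give 20.

**Further compounds**

F1 | step 7 | (5R,6R)-6-[(tert-butyldimethylsilyl)oxy]-3-methyl-5-(prop-1-en-2-yl)cyclohex-2-en-1-one | C=C(C)[C@H]1CC(C)=CC(=O)[C@@H]1O[Si](C)(C)C(C)(C)C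
F2 | step 7 | 8α,9-bis[(tert-butyldimethylsilyl)oxy]-4-epi-1,10-secoeremophila-1,9,11-trien-3-one | C=C(C)[C@H]1C[C@@]([C@H](C)C(=O)C=C)(C)C=C(O[Si](C)(C)C(C)(C)C)[C@@H]1O[Si](C)(C)C(C)(C)C
F3 | step 7 | 3,8α-bis[(tert-butyldimethylsilyl)oxy]-4-epi-10βH-eremophila-2,11-dien-9-one | C=C(C)[C@H]1C[C@@]2(C)[C@H](CC=C(O[Si](C)(C)C(C)(C)C)[C@H]2C)C(=O)[C@@H]1O[Si](C)(C)C(C)(C)C
F4 | step 10 | 8α-[(tert-butyldimethylsilyl)oxy]-9α-hydroxy-10βH-eremophil-11-en-3α-yl 4-nitrobenzoate | C=C(C)[C@H]1C[C@@]2(C)[C@H](CC[C@@H](OC(=O)c3ccc(cc3)[N+](=O)[O-])[C@@H]2C)[C@H](O)[C@@H]1O[Si](C)(C)C(C)(C)C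
F5 | step 10 | 8α-[(tert-butyldimethylsilyl)oxy]-10βH-eremophil-11-ene-3α,9α-diol | C=C(C)[C@H]1C[C@@]2(C)[C@H](CC[C@@H](O)[C@@H]2C)[C@H](O)[C@@H]1O[Si](C)(C)C(C)(C)C
F6 | step 11 | 3α-angeloyloxy-8α-[(tert-butyldimethylsilyl)oxy]-10βH-eremophil-11-en-9α-yl trifluoromethanesulfonate | C=C(C)[C@H]1C[C@@]2(C)[C@H](CC[C@@H](OC(=O)/C(C)=C\C)[C@@H]2C)[C@H](OS(=O)(=O)C(F)(F)F)[C@@H]1O[Si](C)(C)C(C)(C)C
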